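## Retrosynthetic overview

- **Numbering and feature.** The oxolane is numbered O1, C2 (guaiacyl), C3 (bears hydroxymethyl C6), C4 (bears veratryl-methylene C7), C5. The route rests on the vicinal pair C3/C4. Each carries one oxygenated carbon (C6, C5) and one benzylic carbon (C2, C7), so the chain C6–C3–C4–C5 is a butenolide skeleton whose α- and β-carbons can take up C2 and C7.
- **Last bond made: O1–C2.** The oxolane is the only ring of the target and is formed last. It closes from the open (2R,3R)-dibenzylbutane-1,4-diol through the para-quinone methide of the free guaiacyl phenol.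
- **Diol to lactone.** The diol goes back to a trans,trans 2-benzyl-3-dithianyl-4-menthyloxybutyrolactone, where the carbonyl carbon is C6, the acetal carbon is C5 and the dithiane carbon is C7. Its lactone ring is the former furan ring of furfural, and hydride opens it.
- **Key disconnection.** C4–C7 and C3–C2 are made in one pot from the (5R)-menthyloxybutenolide, the lithiated veratraldehyde dithiane and O-benzylvanillyl bromide.
- **Components.** These come from furfural and (−)-menthol, from veratraldehyde, and from vanillin.

Key step: step 7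

Remark: the SMILES is read as (2S,3R,4R), with the aryl group at C2 trans to C6 and C6 cis to C7. Target atom labels are used throughout. Excess W-2 Raney nickel is taken to cleave the aryl benzyl ether together with the dithiane, so both cleavages are planned as one operation.

## Route

Step 1
Reactants: 1 furfural
Product: 3 5-hydroxyfuran-2(5H)-one (racemic hemiacetal), via furfural endoperoxide 2 (not isolated)
Conditions: O2, methylene blue (cat.), hν (visible), MeOH, 15–20 °C
Reagents that add atoms: dioxygen, O=O
Why: Sensitised singlet-oxygen [4+2] cycloaddition to the furan should give endoperoxide 2, which methanol fragments at the formyl group to the hydroxybutenolide, and the hemiacetal carbon is configurationally labile so no stereocentre needs control here.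

Step 2
Reactants: 3 5-hydroxyfuran-2(5H)-one; 4 (−)-menthol
Product: 6 (5R)-5-(l-menthyloxy)furan-2(5H)-one, via C5 epimer 5 (not isolated)
Conditions: camphor-10-sulfonic acid (cat.), toluene, reflux (Dean–Stark); crystallisation from hexane; mother liquor re-equilibrated with the same acid and recrystallised
Reagents that add atoms: none
Why: Acid-catalysed acetalisation should give both C5 epimers, and because acid interconverts 5 and 6 while only 6 crystallises, the C5 configuration is set by crystallisation-driven epimerisation with the menthyl group as chiral reference.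

Step 3
Reactants: 7 veratraldehyde
Product: 8 2-(3,4-dimethoxyphenyl)-1,3-dithiane
Conditions: HS(CH2)3SH, BF3·OEt2 (cat.), CH2Cl2, 0 °C → rt
Reagents that add atoms: propane-1,3-dithiol, SCCCS
Why: Lewis-acid-catalysed dithioacetalisation of an aromatic aldehyde turns the formyl carbon (later C7) into an acyl-anion equivalent for Corey–Seebach umpolung.

Step 4
Reactants: 9 vanillin
Product: 10 4-benzyloxy-3-methoxybenzaldehyde
Conditions: BnBr, K2CO3, DMF, rt → 60 °C
Reagents that add atoms: benzyl bromide, BrCc1ccccc1
Why: Williamson ether synthesis on the phenoxide masks the acidic phenol so that it cannot quench the carbanion and enolate of the key step.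

Step 5
Reactants: 10 4-benzyloxy-3-methoxybenzaldehyde
Product: 11 4-benzyloxy-3-methoxybenzyl alcohol
Conditions: NaBH4, MeOH, 0 °C
Reagents that add atoms: none
Why: Borohydride reduction of an aromatic aldehyde leaves the benzyl and methyl ethers untouched.

Step 6
Reactants: 11 4-benzyloxy-3-methoxybenzyl alcohol
Product: 12 4-benzyloxy-3-methoxybenzyl bromide
Conditions: PBr3, Et2O, 0 °C; used at once
Reagents that add atoms: phosphorus tribromide, BrP(Br)Br
Why: Bromination through the phosphite ester with SN2 displacement by bromide is standard for electron-rich benzylic alcohols, and the labile bromide is carried on without storage.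

Step 7
Reactants: 6 (5R)-5-(l-menthyloxy)furan-2(5H)-one; 8 2-(3,4-dimethoxyphenyl)-1,3-dithiane; 12 4-benzyloxy-3-methoxybenzyl bromide
Product: 15 (3R,4R,5R)-3-(4-benzyloxy-3-methoxybenzyl)-4-[2-(3,4-dimethoxyphenyl)-1,3-dithian-2-yl]-5-(l-menthyloxy)dihydrofuran-2(3H)-one, via 2-lithiodithiane 13 (not isolated), via lithium lactone enolate 14 (not isolated)
Conditions: 8, n-BuLi, THF, −78 → −30 °C; 6, THF, −78 °C; then 12, DMPU, −78 → 0 °C; aq. NH4Cl
Reagents that add atoms: none
Why: n-BuLi removes the acetal proton of dithiane 8 to give the sulfur- and aryl-stabilised carbanion 13, which adds in Michael fashion to the β-carbon of butenolide 6 (bond C4–C7) to give lithium enolate 14, and 14 is then benzylated at its α-carbon by bromide 12 in an SN2 reaction (bond C3–C2). The closest known reaction type is the tandem conjugate addition–enolate alkylation of lithiated aryl dithioacetals on butenolides and 5-alkoxyfuran-2(5H)-ones. No ring is closed in this step; the lactone ring is only carried along. C4 is controlled by the acetal carbon C5, whose menthyloxy group covers one face of the flat butenolide so that 13 enters anti to it, and C3 is controlled by the new C4 centre, whose quaternary dithianyl group covers one face of the enolate so that 12 enters anti to it, which should give the 3,4-trans-4,5-trans lactone with (3R,4R) configuration. The step needs 1,4- over 1,2-addition, secured by the soft delocalised anion whose carbonyl addition is reversible while conjugate addition leads to the stable enolate, and it needs clean C-monoalkylation before retro-Michael loss, secured by the reactive benzylic bromide, the DMPU co-solvent, the low temperature and the crowding of the product α-carbon. Because C6 and not C2 is the lactone ring atom on C3, this trans lactone maps onto the cis relation of C6 and C7 on the later oxolane.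

Step 8
Reactants: 15 trans,trans benzyl dithianyl menthyloxy lactone
Product: 16 (3R,4R,5R)-4-(3,4-dimethoxybenzyl)-3-(4-hydroxy-3-methoxybenzyl)-5-(l-menthyloxy)dihydrofuran-2(3H)-one
Conditions: Raney nickel (W-2, washed neutral, large excess), EtOH–THF, reflux
Reagents that add atoms: none
Why: Mozingo-type Raney nickel desulfurisation of the benzylic dithioketal turns the dithiane carbon into methylene C7 while the same hydrogen-rich catalyst hydrogenolyses the aryl benzyl ether, and the lactone, menthyl acetal, methyl ethers and the C3 and C4 centres (already in the more stable trans array) should not be affected by the neutral catalyst.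

Step 9
Reactants: 16 phenolic dibenzyl menthyloxy lactone
Product: 17 (2R,3R)-2-(3,4-dimethoxybenzyl)-3-(4-hydroxy-3-methoxybenzyl)butane-1,4-diol
Conditions: LiAlH4 (excess), THF, 0 °C → reflux
Reagents that add atoms: none
Why: LiAlH4 reduction of a γ-alkoxy lactone opens the ring, unmasks the acetal carbon by loss of menthoxide and reduces it as well, so the carbonyl carbon becomes C6H2OH and the acetal carbon C5H2OH, the auxiliary is released for recovery, and C3 and C4 pass through unchanged because reduction is faster than enolisation.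

Step 10
Reactants: 17 phenolic dibenzylbutanediol
Product: 19 4'-O-methyllariciresinol [(2S,3R,4R)-4-(3,4-dimethoxybenzyl)-2-(4-hydroxy-3-methoxyphenyl)-3-(hydroxymethyl)oxolane], via para-quinone methide 18 (not isolated)
Conditions: DDQ (1.0 equiv, slow addition to a dilute solution), 4 Å MS, CH2Cl2–1,4-dioxane, 0 °C
Reagents that add atoms: none
Why: DDQ dehydrogenation of the para-alkylphenol, the most easily oxidised site, should give para-quinone methide 18 by benzylic hydride abstraction at C2, and the C5 hydroxyl captures C2 in a 5-exo-trig 1,6-oxa-conjugate addition (the C6 hydroxyl could only form an oxetane, and the cold, acid-poor medium disfavours Friedel–Crafts attack by the veratryl ring), the aryl group taking the face of the forming ring opposite to C6 so that C2 is set S and trans to C3.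

## Compound list

1 | furfural | O=Cc1ccco1 | starting material
2 | 2,3,7-trioxabicyclo[2.2.1]hept-5-ene-1-carbaldehyde (furfural endoperoxide, racemic) | O=CC12OOC(O1)C=C2 | intermediate
3 | 5-hydroxyfuran-2(5H)-one (racemic) | O=C1OC(O)C=C1 | intermediate
4 | (−)-menthol, (1R,2S,5R) | C[C@@H]1CC[C@H]([C@@H](C1)O)C(C)C | starting material
5 | (5S)-5-(l-menthyloxy)furan-2(5H)-one | O=C1O[C@H](O[C@@H]2C[C@H](C)CC[C@H]2C(C)C)C=C1 | intermediate
6 | (5R)-5-(l-menthyloxy)furan-2(5H)-one | O=C1O[C@@H](O[C@@H]2C[C@H](C)CC[C@H]2C(C)C)C=C1 | intermediate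
7 | veratraldehyde | COc1ccc(C=O)cc1OC | starting material
8 | 2-(3,4-dimethoxyphenyl)-1,3-dithiane | COc1ccc(C2SCCCS2)cc1OC | intermediate
9 | vanillin | COc1cc(C=O)ccc1O | starting material
10 | 4-benzyloxy-3-methoxybenzaldehyde | COc1cc(C=O)ccc1OCc1ccccc1 | intermediate
11 | 4-benzyloxy-3-methoxybenzyl alcohol | COc1cc(CO)ccc1OCc1ccccc1 | intermediate
12 | 4-benzyloxy-3-methoxybenzyl bromide | COc1cc(CBr)ccc1OCc1ccccc1 | intermediate
13 | 2-lithio-2-(3,4-dimethoxyphenyl)-1,3-dithiane | [Li]C1(SCCCS1)c1ccc(OC)c(OC)c1 | intermediate
14 | lithium enolate of the (4R,5R) conjugate adduct | [Li]OC1=C[C@@H](C2(SCCCS2)c2ccc(OC)c(OC)c2)[C@H](O[C@@H]2C[C@H](C)CC[C@H]2C(C)C)O1 | intermediate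
15 | (3R,4R,5R)-3-(4-benzyloxy-3-methoxybenzyl)-4-[2-(3,4-dimethoxyphenyl)-1,3-dithian-2-yl]-5-(l-menthyloxy)dihydrofuran-2(3H)-one | O=C1O[C@@H](O[C@@H]2C[C@H](C)CC[C@H]2C(C)C)[C@H](C2(SCCCS2)c2ccc(OC)c(OC)c2)[C@H]1Cc1ccc(OCc2ccccc2)c(OC)c1 | intermediate
16 | (3R,4R,5R)-4-(3,4-dimethoxybenzyl)-3-(4-hydroxy-3-methoxybenzyl)-5-(l-menthyloxy)dihydrofuran-2(3H)-one | O=C1O[C@@H](O[C@@H]2C[C@H](C)CC[C@H]2C(C)C)[C@H](Cc2ccc(OC)c(OC)c2)[C@H]1Cc1ccc(O)c(OC)c1 | intermediate
17 | (2R,3R)-2-(3,4-dimethoxybenzyl)-3-(4-hydroxy-3-methoxybenzyl)butane-1,4-diol | OC[C@H](Cc1ccc(OC)c(OC)c1)[C@H](CO)Cc1ccc(O)c(OC)c1 | intermediate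
18 | para-quinone methide of 17 (2-methoxy-4-alkylidenecyclohexa-2,5-dienone, alkene geometry open) | COC1=CC(=C[C@@H](CO)[C@H](CO)Cc2ccc(OC)c(OC)c2)C=CC1=O | intermediate
19 | 4'-O-methyllariciresinol, (2S,3R,4R) | COc1cc([C@H]2OC[C@H](Cc3ccc(OC)c(OC)c3)[C@@H]2CO)ccc1O | target

## Step count

Total step count: 10.
Longest linear sequence: 7 (steps 4, 5, 6, 7, 8, 9, 10, from vanillin).

## Steps most likely to fail

**1. Step 10, oxidative closure**

- What may go wrong:
  - carbon attack of the veratryl ring on the activated quinone methide in place of oxygen attack;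
  - acid-promoted re-ionisation of the new benzylic ether;
  - tautomerisation of the quinone methide to a styrene with loss of the C3 centre;
  - further oxidation of the still phenolic product.
- Fallback: bring the C2 oxygen in at the ketone level by exchanging the roles of the two arenes in the same three-component reaction. It sets out from 10 and 6 and returns at 19.
- Compound 10 and propane-1,3-dithiol with BF3·OEt2 should give 2-(4-benzyloxy-3-methoxyphenyl)-1,3-dithiane F1.
- n-BuLi converts it into the 2-lithio derivative F2. Addition to 6 gives the lithium lactone enolate F3.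
- Commercial 3,4-dimethoxybenzyl bromide traps the enolate as the trans,trans lactone F4. In F4 the dithiane carbon is C2, the β-carbon C3, the α-carbon C4, the carbonyl carbon C5 and the acetal carbon C6. The derived butanediol skeleton is pseudo-C2-symmetric, so the same (3R,4R) configuration results.
- MeI and CaCO3 in aqueous MeCN unmask the aryl ketone F5. LiAlH4 then gives the benzylic triol F6, and either carbinol epimer serves.
- Catalytic camphor-10-sulfonic acid in CH2Cl2 closes the oxolane by SN1-type displacement of the benzylic hydroxyl by the C5 hydroxyl, giving the 2,3-trans O-benzyl ether of the target F7.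
- Brief hydrogenolysis (H2, Pd/C, EtOAc) gives 19.

**2. Step 7, three-component coupling**

- What may go wrong:
  - competing carbonyl addition;
  - slow benzylation of the crowded enolate, with retro-Michael loss or proton transfer;
  - decay of the labile bromide before it is consumed.
- Fallback: separate the two bond formations, so that each is run and purified on its own. It sets out from 6 and 8 and returns at 15.
- Carbanion 13 is added to 6 as before, but the enolate is protonated at −78 °C with aq. NH4Cl.
- The Michael adduct (4R,5R)-4-[2-(3,4-dimethoxyphenyl)-1,3-dithian-2-yl]-5-(l-menthyloxy)dihydrofuran-2(3H)-one F8 is isolated and crystallised.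
- Enolate 14 is then regenerated from it with LiN(SiMe3)2 in THF–DMPU at −78 °C and benzylated with freshly made 12. The same anti approach to the dithianyl group gives 15.

**3. Step 8, combined desulfurisation and debenzylation**

- What may go wrong:
  - incomplete cleavage of the benzyl ether;
  - retention of the phenol on the nickel surface;
  - opening of the lactone acetal by residual alkali in ethanol.
- Fallback: decouple the two cleavages and move the debenzylation behind the hydride step. It sets out from 15 and returns at 17.
- Nickel boride made in the flask (NiCl2·6H2O, NaBH4, MeOH–THF, 0 °C) removes only sulfur and should give the benzyl-protected dibenzyl menthyloxy lactone F9.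
- LiAlH4 in THF gives the benzyl-protected diol F10.
- Sulfur is now absent, so H2 with Pd/C in EtOH cleaves the benzyl ether to 17.

## Further compounds

F1 | step 10 | 2-(4-benzyloxy-3-methoxyphenyl)-1,3-dithiane | COc1cc(C2SCCCS2)ccc1OCc1ccccc1
F2 | step 10 | 2-lithio-2-(4-benzyloxy-3-methoxyphenyl)-1,3-dithiane | [Li]C1(SCCCS1)c1ccc(OCc2ccccc2)c(OC)c1
F3 | step 10 | lithium lactone enolate from F2 and 6 | [Li]OC1=C[C@@H](C2(SCCCS2)c2ccc(OCc3ccccc3)c(OC)c2)[C@H](O[C@@H]2C[C@H](C)CC[C@H]2C(C)C)O1
F4 | step 10 | (3R,4R,5R)-4-[2-(4-benzyloxy-3-methoxyphenyl)-1,3-dithian-2-yl]-3-(3,4-dimethoxybenzyl)-5-(l-menthyloxy)dihydrofuran-2(3H)-one | O=C1O[C@@H](O[C@@H]2C[C@H](C)CC[C@H]2C(C)C)[C@H](C2(SCCCS2)c2ccc(OCc3ccccc3)c(OC)c2)[C@H]1Cc1ccc(OC)c(OC)c1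
F5 | step 10 | (3R,4R,5R)-4-(4-benzyloxy-3-methoxybenzoyl)-3-(3,4-dimethoxybenzyl)-5-(l-menthyloxy)dihydrofuran-2(3H)-one | O=C1O[C@@H](O[C@@H]2C[C@H](C)CC[C@H]2C(C)C)[C@H](C(=O)c2ccc(OCc3ccccc3)c(OC)c2)[C@H]1Cc1ccc(OC)c(OC)c1
F6 | step 10 | (2R,3R)-2-[(4-benzyloxy-3-methoxyphenyl)(hydroxy)methyl]-3-(3,4-dimethoxybenzyl)butane-1,4-diol (carbinol epimers) | OC[C@H](Cc1ccc(OC)c(OC)c1)[C@H](CO)C(O)c1ccc(OCc2ccccc2)c(OC)c1
F7 | step 10 | O-benzyl ether of 4'-O-methyllariciresinol, (2S,3R,4R) | COc1cc([C@H]2OC[C@H](Cc3ccc(OC)c(OC)c3)[C@@H]2CO)ccc1OCc1ccccc1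
F8 | step 7 | (4R,5R)-4-[2-(3,4-dimethoxyphenyl)-1,3-dithian-2-yl]-5-(l-menthyloxy)dihydrofuran-2(3H)-one | O=C1O[C@@H](O[C@@H]2C[C@H](C)CC[C@H]2C(C)C)[C@H](C2(SCCCS2)c2ccc(OC)c(OC)c2)C1
F9 | step 8 | (3R,4R,5R)-3-(4-benzyloxy-3-methoxybenzyl)-4-(3,4-dimethoxybenzyl)-5-(l-menthyloxy)dihydrofuran-2(3H)-one | O=C1O[C@@H](O[C@@H]2C[C@H](C)CC[C@H]2C(C)C)[C@H](Cc2ccc(OC)c(OC)c2)[C@H]1Cc1ccc(OCc2ccccc2)c(OC)c1
F10 | step 8 | (2R,3R)-2-(4-benzyloxy-3-methoxybenzyl)-3-(3,4-dimethoxybenzyl)butane-1,4-diol | OC[C@H](Cc1ccc(OC)c(OC)c1)[C@H](CO)Cc1ccc(OCc2ccccc2)c(OC)c1
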